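**Plan**

1. Retrosynthesis: the methyl-bearing cyclohexene of the decalin (ring B) is cut at C4a–C5 and C8–C8a, a Diels–Alder union of a zingiberene-type dienoic acid (ring A, dienophile) with a triene. The triene is cut at the single bond between its trisubstituted alkene and the terminal diene (Suzuki–Miyaura). The saturated carboxycyclohexane (ring C; C1 = CO2H carbon, C4 = carbon bearing the propenyl chain) is cut at C1–C6 and C2–C3.
2. Enabling feature: in ring C the CO2H on C1 and the chain on C4 are 1,4-related, so C1–C2 is an acrylate unit and C3–C4–C5–C6 a 2-substituted butadiene; a "para" [4+2] makes both bonds at once. A C4=C5 ring alkene and a silyloxy group on the side-chain carbon are oxidation-level helpers, removed in steps 4 and 5.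
3. Forward order: ring C (steps 1–5), E-alkenyl boronate and triene (6–8), ring A from (S)-citronellal and methyl vinyl ketone (9–11), ring B last by intermolecular Diels–Alder (12), ester hydrolysis (13).
4. Stereochemistry: side-chain centre from (S)-citronellal; ring A centre by catalyst-controlled enamine Michael addition; C4a, C5 and C8a by a CO2H-endo cycloaddition anti to the ring A side chain; trans ring C by ester-directed hydrogenation (also the thermodynamic isomer); E alkenes by boron–Wittig olefination, syn hydrozirconation and stereoretentive coupling.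

Key step: step 3

Remark: ring C is a trans-1,4-disubstituted cyclohexane with no independent stereocentre, so 6–9 are carried as racemates or achiral compounds. Decalin numbering used: C1 (CH2), C2 (side chain), C3=C4, C4a (CO2H), C5 (alkenyl), C6=C7 (methyl on C7), C8, C8a.

**Route**

Step 1
Reactants: 1 (±)-but-3-yn-2-ol
Product: 2 tert-butyl(but-3-yn-2-yloxy)dimethylsilane (racemic)
Conditions: TBSCl, imidazole, DMF, 0 °C to rt
Reagents that add atoms: tert-butyldimethylsilyl chloride (TBSCl), CC(C)(C)[Si](C)(C)Cl
Why: Standard imidazole-promoted silylation of a secondary propargylic alcohol; the silyl ether masks the future acetyl oxygen through the Lewis-acidic cycloaddition.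

Step 2
Reactants: 2 tert-butyl(but-3-yn-2-yloxy)dimethylsilane; 3 ethylene
Product: 4 tert-butyldimethyl[(3-methylidenepent-4-en-2-yl)oxy]silane (racemic)
Conditions: ethylene (1 atm), second-generation Grubbs catalyst RuCl2(=CHPh)(PCy3)(H2IMes) (5 mol%), toluene, 80 °C
Reagents that add atoms: none
Why: Cross enyne metathesis of a terminal alkyne with ethylene places one CH2 on each alkyne carbon and gives the 2-substituted 1,3-butadiene directly; propargylic silyl ethers are good substrates for this reaction type.

Step 3
Reactants: 4 tert-butyldimethyl[(3-methylidenepent-4-en-2-yl)oxy]silane; 5 methyl acrylate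
Product: 6 methyl 4-[1-(tert-butyldimethylsilyloxy)ethyl]cyclohex-3-ene-1-carboxylate (racemic, both diastereomers)
Conditions: Et2AlCl (20 mol%), CH2Cl2, −78 to −20 °C
Reagents that add atoms: none
Why: A concerted, asynchronous [4+2] cycloaddition (Lewis-acid-catalysed Diels–Alder reaction) between the s-cis 2-substituted butadiene 4 and aluminium-bound methyl acrylate forms the bond from the acrylate β-carbon to the diene CH2 next to the substituted carbon and the bond from the acrylate α-carbon to the distal CH2 in one operation. The closest known reaction type is the AlCl3- or Et2AlCl-catalysed addition of acrylates to isoprene and myrcene, which gives the 1,4-("para") cyclohexene. Ring C is closed by intermolecular suprafacial–suprafacial [4+2] closure of two open-chain partners. The only new stereocentre, the ester-bearing ring carbon, forms as a racemate and needs no control because the final trans-1,4-cyclohexane has no independent stereocentre; the ring alkene and the silyloxy carbon are helpers that steps 4 and 5 remove. The step needs para over meta regioselectivity, which the larger HOMO coefficient at the CH2 adjacent to the substituted diene carbon and the strongly polarised acrylate–aluminium complex should secure, and the branched 2-substituent favours the reactive s-cis conformer. The secondary silyl ether should tolerate substoichiometric Et2AlCl at low temperature.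

Step 4
Reactants: 6 methyl 4-[1-(tert-butyldimethylsilyloxy)ethyl]cyclohex-3-ene-1-carboxylate
Product: 7 methyl trans-4-[1-(tert-butyldimethylsilyloxy)ethyl]cyclohexane-1-carboxylate (racemic at the carbinol carbon)
Conditions: H2 (1 atm), [Ir(cod)(PCy3)(py)]PF6 (3 mol%), CH2Cl2, rt
Reagents that add atoms: none
Why: Carbonyl-directed homogeneous hydrogenation: the cationic iridium binds the ester carbonyl and delivers H2 to the alkene face syn to it, so the new C–H is cis to CO2Me and the side chain ends trans, which is also the diequatorial thermodynamic isomer.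

Step 5
Reactants: 7 methyl trans-4-[1-(tert-butyldimethylsilyloxy)ethyl]cyclohexane-1-carboxylate
Product: 9 methyl trans-4-acetylcyclohexane-1-carboxylate, via carbinol 8 (not isolated)
Conditions: CrO3, aq. H2SO4 (Jones reagent), acetone, 0 °C to rt
Reagents that add atoms: none
Why: Jones oxidation cleaves the secondary silyl ether under its acidic conditions and oxidises the liberated alcohol to the methyl ketone in the same flask; the methyl ester is inert and the trans (diequatorial) arrangement is the stable one.

Step 6
Reactants: 9 methyl trans-4-acetylcyclohexane-1-carboxylate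
Product: 10 methyl trans-4-[(1E)-1-(4,4,5,5-tetramethyl-1,3,2-dioxaborolan-2-yl)prop-1-en-2-yl]cyclohexane-1-carboxylate
Conditions: bis(pinacolboryl)methane, lithium 2,2,6,6-tetramethylpiperidide (LiTMP), THF, 0 °C; then 9, −78 °C to rt
Reagents that add atoms: bis(4,4,5,5-tetramethyl-1,3,2-dioxaborolan-2-yl)methane, CC1(C)OB(CB2OC(C)(C)C(C)(C)O2)OC1(C)C
Why: Boron–Wittig olefination: the lithiated geminal diboronate adds to the ketone and the β-alkoxy boronate undergoes syn B–O elimination, the remaining boryl group expected anti to the bulkier cyclohexyl group (E); the stabilised carbanion should not attack the ester at low temperature.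

Step 7
Reactants: 11 2-methylbut-1-en-3-yne
Product: 13 (1E)-1-iodo-3-methylbuta-1,3-diene, via dienylzirconocene chloride 12 (not isolated)
Conditions: Cp2Zr(H)Cl, THF, rt; then I2, 0 °C (product used as a solution)
Reagents that add atoms: iodine, II
Why: Hydrozirconation of the terminal alkyne is syn with zirconium on the terminal carbon, and iodinolysis with retention gives the E dienyl iodide.

Step 8
Reactants: 10 methyl trans-4-[(1E)-1-(4,4,5,5-tetramethyl-1,3,2-dioxaborolan-2-yl)prop-1-en-2-yl]cyclohexane-1-carboxylate; 13 (1E)-1-iodo-3-methylbuta-1,3-diene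
Product: 14 methyl trans-4-[(2E,4E)-6-methylhepta-2,4,6-trien-2-yl]cyclohexane-1-carboxylate
Conditions: Pd(dppf)Cl2 (5 mol%), K3PO4, THF/H2O, 50 °C
Reagents that add atoms: none
Why: Suzuki–Miyaura coupling proceeds with retention at both alkenyl partners, so the E,E-triene should form with the ester untouched.

Step 9
Reactants: 15 (S)-citronellal; 16 methyl vinyl ketone
Product: 18 (4R)-4-[(2S)-6-methylhept-5-en-2-yl]cyclohex-2-en-1-one, via keto aldehyde 17 (not isolated)
Conditions: (R)-2-[methoxy(diphenyl)methyl]pyrrolidine (5 mol%), ethyl 3,4-dihydroxybenzoate (20 mol%), neat, 4 °C; then LiOH, iPrOH, rt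
Reagents that add atoms: none
Why: Enamine-catalysed Michael addition to an enone followed by intramolecular aldol condensation: the (R)-diarylprolinol ether shields one face of the E-enamine so the enone adds to give the (R) ring carbon under catalyst control, and mild LiOH closes the cyclohexenone without epimerising the new centre.

Step 10
Reactants: 18 (4R)-4-[(2S)-6-methylhept-5-en-2-yl]cyclohex-2-en-1-one
Product: 20 (4R)-4-[(2S)-6-methylhept-5-en-2-yl]cyclohexa-1,5-dien-1-yl trifluoromethanesulfonate, via lithium dienolate 19 (not isolated)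
Conditions: LiN(iPr)2 (LDA), THF, −78 °C; then PhNTf2, −78 to 0 °C
Reagents that add atoms: N-phenylbis(trifluoromethanesulfonimide) (PhNTf2), O=S(=O)(N(c1ccccc1)S(=O)(=O)C(F)(F)F)C(F)(F)F
Why: Kinetic α′-deprotonation of the enone gives the cross-conjugated dienolate, which is O-triflated; the γ-stereocentre is not touched under kinetic conditions.

Step 11
Reactants: 20 (4R)-4-[(2S)-6-methylhept-5-en-2-yl]cyclohexa-1,5-dien-1-yl trifluoromethanesulfonate
Product: 21 (4R)-4-[(2S)-6-methylhept-5-en-2-yl]cyclohexa-1,5-diene-1-carboxylic acid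
Conditions: Pd(OAc)2 (5 mol%), dppf (10 mol%), CO (1 atm), H2O, Et3N, DMF, 60 °C; cold dilute HCl work-up, used at once
Reagents that add atoms: carbon monoxide, [C-]#[O+]; water, O
Why: Palladium-catalysed hydroxycarbonylation of an enol triflate (oxidative addition, CO insertion, capture of the acylpalladium by water) gives the 2-carboxy-1,3-diene, held in the flask as its carboxylate, which should suppress self-dimerisation.

Step 12
Reactants: 21 (4R)-4-[(2S)-6-methylhept-5-en-2-yl]cyclohexa-1,5-diene-1-carboxylic acid; 14 methyl trans-4-[(2E,4E)-6-methylhepta-2,4,6-trien-2-yl]cyclohexane-1-carboxylate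
Product: 22 (2R,4aR,5S,8aR)-5-{(1E)-2-[trans-4-(methoxycarbonyl)cyclohexyl]prop-1-en-1-yl}-7-methyl-2-[(2S)-6-methylhept-5-en-2-yl]-1,2,4a,5,8,8a-hexahydronaphthalene-4a-carboxylic acid (cis ring fusion; CO2H, H-8a and the C5 alkenyl group on one face; C2 side chain cis to CO2H)
Conditions: 14 (1 equiv), 21 (1.5 equiv, added in portions), toluene (about 2 M), BHT (cat.), 90 °C, argon, dark
Reagents that add atoms: none
Why: Normal-electron-demand Diels–Alder reaction with the 2-carboxy-1,3-diene as dienophile, modelled on the presumed biogenetic heterodimerisation: the CH2 terminus of the isoprenyl diene of 14 bonds to the β-carbon of 21 and the alkenyl-bearing terminus to the α-carbon (ortho and para effects reinforce), CO2H lies endo so the E-alkenyl group ends cis to it, and the diene approaches the face anti to the C4 side chain, which together should set C4a, C5 and C8a; the inner diene of 14 cannot reach s-cis because of its fully substituted terminus.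

Step 13
Reactants: 22 (2R,4aR,5S,8aR)-5-{(1E)-2-[trans-4-(methoxycarbonyl)cyclohexyl]prop-1-en-1-yl}-7-methyl-2-[(2S)-6-methylhept-5-en-2-yl]-1,2,4a,5,8,8a-hexahydronaphthalene-4a-carboxylic acid
Product: 23 (2R,4aR,5S,8aR)-5-[(1E)-2-(trans-4-carboxycyclohexyl)prop-1-en-1-yl]-7-methyl-2-[(2S)-6-methylhept-5-en-2-yl]-1,2,4a,5,8,8a-hexahydronaphthalene-4a-carboxylic acid (target)
Conditions: LiOH, THF/MeOH/H2O, rt; then 1 M HCl
Reagents that add atoms: lithium hydroxide, [Li+].[OH-]
Why: Saponification of the unhindered secondary methyl ester; the angular acid is already free and the equatorial carboxylate on ring C is the thermodynamic one, so no stereocentre is at risk.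

**Compound list**

1 | (±)-but-3-yn-2-ol | CC(O)C#C | starting material
2 | tert-butyl(but-3-yn-2-yloxy)dimethylsilane | CC(O[Si](C)(C)C(C)(C)C)C#C | intermediate
3 | ethylene | C=C | starting material
4 | tert-butyldimethyl[(3-methylidenepent-4-en-2-yl)oxy]silane | CC(O[Si](C)(C)C(C)(C)C)C(=C)C=C | intermediate
5 | methyl acrylate | C=CC(=O)OC | starting material
6 | methyl 4-[1-(tert-butyldimethylsilyloxy)ethyl]cyclohex-3-ene-1-carboxylate | COC(=O)C1CCC(=CC1)C(C)O[Si](C)(C)C(C)(C)C | intermediate
7 | methyl trans-4-[1-(tert-butyldimethylsilyloxy)ethyl]cyclohexane-1-carboxylate | COC(=O)[C@H]1CC[C@H](C(C)O[Si](C)(C)C(C)(C)C)CC1 | intermediate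
8 | methyl trans-4-(1-hydroxyethyl)cyclohexane-1-carboxylate | COC(=O)[C@H]1CC[C@H](C(C)O)CC1 | intermediate
9 | methyl trans-4-acetylcyclohexane-1-carboxylate | COC(=O)[C@H]1CC[C@H](C(C)=O)CC1 | intermediate
10 | methyl trans-4-[(1E)-1-(4,4,5,5-tetramethyl-1,3,2-dioxaborolan-2-yl)prop-1-en-2-yl]cyclohexane-1-carboxylate | COC(=O)[C@H]1CC[C@H](/C(C)=C/B2OC(C)(C)C(C)(C)O2)CC1 | intermediate
11 | 2-methylbut-1-en-3-yne | C=C(C)C#C | starting material
12 | chlorobis(cyclopentadienyl)[(1E)-3-methylbuta-1,3-dien-1-yl]zirconium | C=C(C)/C=C/[Zr](Cl)(C1C=CC=C1)C1C=CC=C1 | intermediate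
13 | (1E)-1-iodo-3-methylbuta-1,3-diene | C=C(C)/C=C/I | intermediate
14 | methyl trans-4-[(2E,4E)-6-methylhepta-2,4,6-trien-2-yl]cyclohexane-1-carboxylate | COC(=O)[C@H]1CC[C@H](/C(C)=C/C=C/C(C)=C)CC1 | intermediate
15 | (S)-citronellal | C[C@H](CC=O)CCC=C(C)C | starting material
16 | methyl vinyl ketone | CC(=O)C=C | starting material
17 | (2R,3S)-3,7-dimethyl-2-(3-oxobutyl)oct-6-enal | O=C[C@H](CCC(C)=O)[C@@H](C)CCC=C(C)C | intermediate
18 | (4R)-4-[(2S)-6-methylhept-5-en-2-yl]cyclohex-2-en-1-one | O=C1C=C[C@@H]([C@@H](C)CCC=C(C)C)CC1 | intermediate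
19 | lithium (4R)-4-[(2S)-6-methylhept-5-en-2-yl]cyclohexa-1,5-dien-1-olate | [Li]OC1=CC[C@@H](C=C1)[C@@H](C)CCC=C(C)C | intermediate
20 | (4R)-4-[(2S)-6-methylhept-5-en-2-yl]cyclohexa-1,5-dien-1-yl trifluoromethanesulfonate | O=S(=O)(OC1=CC[C@@H](C=C1)[C@@H](C)CCC=C(C)C)C(F)(F)F | intermediate
21 | (4R)-4-[(2S)-6-methylhept-5-en-2-yl]cyclohexa-1,5-diene-1-carboxylic acid | OC(=O)C1=CC[C@@H](C=C1)[C@@H](C)CCC=C(C)C | intermediate
22 | (2R,4aR,5S,8aR)-5-{(1E)-2-[trans-4-(methoxycarbonyl)cyclohexyl]prop-1-en-1-yl}-7-methyl-2-[(2S)-6-methylhept-5-en-2-yl]-1,2,4a,5,8,8a-hexahydronaphthalene-4a-carboxylic acid | CC(C)=CCC[C@H](C)[C@@H]1C=C[C@]2(C(=O)O)[C@@H](CC(C)=C[C@H]2/C=C(\C)[C@H]2CC[C@H](C(=O)OC)CC2)C1 | intermediate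
23 | (2R,4aR,5S,8aR)-5-[(1E)-2-(trans-4-carboxycyclohexyl)prop-1-en-1-yl]-7-methyl-2-[(2S)-6-methylhept-5-en-2-yl]-1,2,4a,5,8,8a-hexahydronaphthalene-4a-carboxylic acid | CC(C)=CCC[C@H](C)[C@@H]1C=C[C@]2(C(=O)O)[C@@H](CC(C)=C[C@H]2/C=C(\C)[C@H]2CC[C@H](C(=O)O)CC2)C1 | target

**Summary**

Total step count: 13. Longest linear sequence: 9 steps (1, 2, 3, 4, 5, 6, 8, 12, 13).

Steps most likely to fail:

1. Step 12. The cycloaddition may be outrun by self-dimerisation or aromatisation of the dienoic acid, or may proceed with insufficient endo or facial selectivity. The fallback moves the dienophile to the aldehyde oxidation level and uses Lewis-acid activation; it sets out from 20 and returns at 22. Triflate 20 would be formylated by palladium-catalysed reductive carbonylation (Pd(PPh3)4, CO, Bu3SnH, THF, 50 °C) to (4R)-4-[(2S)-6-methylhept-5-en-2-yl]cyclohexa-1,5-diene-1-carbaldehyde F1. This more electrophilic enal would be combined with 14 under Me2AlCl in CH2Cl2 at −78 °C, where the aluminium-bound formyl group should enforce the endo mode, to give methyl trans-4-{(1E)-1-[(1S,4aR,7R,8aR)-8a-formyl-3-methyl-7-[(2S)-6-methylhept-5-en-2-yl]-1,4,4a,7,8,8a-hexahydronaphthalen-1-yl]prop-1-en-2-yl}cyclohexane-1-carboxylate F2, the 4a-formyl analogue of 22. Pinnick oxidation (NaClO2, NaH2PO4, 2-methyl-2-butene, tBuOH/H2O) would then give 22.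

2. Step 6. The olefination may give poor E/Z control in the elimination, or the ketone may be enolised instead of attacked. The fallback fixes the geometry by a syn carbometalation of an alkyne; it sets out from 9 and returns at 10. Kinetic deprotonation of the methyl group of 9 (LDA, THF, −78 °C) and triflation with PhNTf2 would give methyl trans-4-[1-(trifluoromethanesulfonyloxy)ethenyl]cyclohexane-1-carboxylate F3. Fluoride-induced elimination (Bu4NF·3H2O, DMF, rt) would give methyl trans-4-ethynylcyclohexane-1-carboxylate F4. Copper-catalysed syn methylboration (CuCl, Xantphos, NaOtBu, B2pin2, MeI, THF, rt) places boron on the terminal carbon and methyl on the internal carbon on the same side, which gives 10 with the E geometry fixed by the mechanism.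

3. Step 4. Ester direction may be too weak, so hydrogen is delivered to both faces. The fallback replaces kinetic by thermodynamic control; it sets out from 6 and returns at 9. Heterogeneous hydrogenation of 6 (H2, palladium on carbon, EtOAc) would give 7 together with methyl cis-4-[1-(tert-butyldimethylsilyloxy)ethyl]cyclohexane-1-carboxylate F5. Jones oxidation of the mixture would give 9 together with methyl cis-4-acetylcyclohexane-1-carboxylate F6. Equilibration with NaOMe in MeOH, in which either α-centre can epimerise, should enrich the diequatorial trans isomer, and 9 would be purified by crystallisation or chromatography.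

Further compounds
F1 | step 12 | (4R)-4-[(2S)-6-methylhept-5-en-2-yl]cyclohexa-1,5-diene-1-carbaldehyde | O=CC1=CC[C@@H](C=C1)[C@@H](C)CCC=C(C)C
F2 | step 12 | methyl trans-4-{(1E)-1-[(1S,4aR,7R,8aR)-8a-formyl-3-methyl-7-[(2S)-6-methylhept-5-en-2-yl]-1,4,4a,7,8,8a-hexahydronaphthalen-1-yl]prop-1-en-2-yl}cyclohexane-1-carboxylate (4a-formyl analogue of 22) | CC(C)=CCC[C@H](C)[C@@H]1C=C[C@]2(C=O)[C@@H](CC(C)=C[C@H]2/C=C(\C)[C@H]2CC[C@H](C(=O)OC)CC2)C1
F3 | step 6 | methyl trans-4-[1-(trifluoromethanesulfonyloxy)ethenyl]cyclohexane-1-carboxylate | COC(=O)[C@H]1CC[C@H](C(=C)OS(=O)(=O)C(F)(F)F)CC1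
F4 | step 6 | methyl trans-4-ethynylcyclohexane-1-carboxylate | COC(=O)[C@H]1CC[C@H](C#C)CC1
F5 | step 4 | methyl cis-4-[1-(tert-butyldimethylsilyloxy)ethyl]cyclohexane-1-carboxylate | COC(=O)[C@H]1CC[C@@H](C(C)O[Si](C)(C)C(C)(C)C)CC1
F6 | step 4 | methyl cis-4-acetylcyclohexane-1-carboxylate | COC(=O)[C@H]1CC[C@@H](C(C)=O)CC1
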